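## Retrosynthetic overview
1. The last bond made is C3 (pyran of ring system A)–CH(CH3). C3 of the acetyl-bearing chromene attacks the planar 1-(chromen-6-yl)ethyl cation of ring system B inside a chiral phosphate ion pair. This makes the biosynthetic cation/chromene union catalytic and enantioconvergent, and it sets the (S) centre.
2. The cation comes from the racemic benzylic alcohol, the alcohol from the ketone, and the ketone from O-methylation of the same chromene. One monomer therefore feeds both halves.
3. The monomer comes from 2,4-dihydroxy-6-methoxyacetophenone and 3-methylbut-2-enal by C-alkylation, ortho-quinone methide formation and oxa-6π electrocyclisation, which is the biosynthetic pyran closure.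
4. Ring order: both benzene rings are bought. One pyran-forming operation delivers the pyran of ring system A and, after the split, of ring system B. No ring is formed after the union, and no protecting groups are used.

Assumption: the (R)-configured acid is taken to give the (S) centre; a pilot run fixes the sense, and the mirror-image acid is used instead if needed, with nothing else changed.

## Route

Step 1
Reactants: 1 2,4-dihydroxy-6-methoxyacetophenone; 2 3-methylbut-2-enal (prenal)
Product: 4 1-(5-hydroxy-7-methoxy-2,2-dimethyl-2H-chromen-6-yl)ethan-1-one, via ortho-quinone methide dienone 3 (not isolated)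
Conditions: 2 (1.5 equiv), ethylenediammonium diacetate (20 mol %), toluene, 110 °C, 16 h
Reagents that add atoms: none
Why: Knoevenagel-type C-alkylation by the iminium of 2 occurs at C3 of 1 (between the two hydroxyls, favoured by chelation-induced bond fixation), loss of water gives dienone 3, and its oxa-6π electrocyclisation through the free, non-chelated 4-oxygen closes the pyran as in chromene biosynthesis; no stereocentre is formed.

Step 2
Reactants: 4 1-(5-hydroxy-7-methoxy-2,2-dimethyl-2H-chromen-6-yl)ethan-1-one (the part of the batch not kept for step 4)
Product: 5 1-(5,7-dimethoxy-2,2-dimethyl-2H-chromen-6-yl)ethan-1-one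
Conditions: MeI (3 equiv), K2CO3 (3 equiv), DMF, 50 °C, 12 h
Reagents that add atoms: iodomethane, CI
Why: Williamson O-methylation, in which carbonate in DMF with excess MeI overcomes the hydrogen bond of the chelated phenol, the only acidic site, while the methyl ketone is not enolised by this base; no stereocentre is formed.

Step 3
Reactants: 5 1-(5,7-dimethoxy-2,2-dimethyl-2H-chromen-6-yl)ethan-1-one
Product: 6 rac-1-(5,7-dimethoxy-2,2-dimethyl-2H-chromen-6-yl)ethan-1-ol
Conditions: LiAlH4 (0.6 equiv), THF, 0 °C, 1 h; H2O / 15% aq NaOH / H2O work-up, filtration through basic alumina, used the same day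
Reagents that add atoms: none
Why: LiAlH4 carbonyl reduction of a ketone that the two ortho methoxy groups twist out of conjugation and so keep reactive; the chromene alkene is inert, the racemate is wanted because this centre is erased in step 4, and the alkaline work-up keeps the easily ionised alcohol intact.

Step 4
Reactants: 4 1-(5-hydroxy-7-methoxy-2,2-dimethyl-2H-chromen-6-yl)ethan-1-one; 6 rac-1-(5,7-dimethoxy-2,2-dimethyl-2H-chromen-6-yl)ethan-1-ol
Product: 8 1-{3-[(1S)-1-(5,7-dimethoxy-2,2-dimethyl-2H-chromen-6-yl)ethyl]-5-hydroxy-7-methoxy-2,2-dimethyl-2H-chromen-6-yl}ethan-1-one (target), via benzylic cation 7 (not isolated)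
Conditions: 4 (3 equiv, excess recovered), (R)-3,3'-bis(2,4,6-triisopropylphenyl)-1,1'-binaphthyl-2,2'-diyl hydrogen phosphate (10 mol %), 5 Å MS, toluene, −30 °C, 6 added by syringe pump over 12 h; Et3N quench
Reagents that add atoms: none
Why: Proposed new method: the acid ionises either enantiomer of 6 (a 2,4,6-trioxygenated benzylic alcohol that solvolyses with traces of acid) to the same planar cation 7, held as a contact ion pair, while the phosphoryl oxygen hydrogen-bonds the 5-OH of 4, so that 4 reacts as an ortho-hydroxystyrene through C3 on one face of 7, and loss of H-3 from the C4 cation restores the chromene and fixes the (S) centre (enantioconvergent SN1-type vinylogous Friedel-Crafts alkenylation); the chromene of 6 and of 8 bears no OH and is not recruited by the anion, and excess 4 plus slow addition of 6 hold back its self-alkylation; the closest known reaction types are chiral phosphoric acid catalysed substitutions of ionisable benzylic and 3-indolyl carbinols by ortho-hydroxystyrenes, chiral contact-ion-pair allylic substitutions by phenols, and the acid dimerisation of 2,2-dimethylchromenes, in which C3 of one chromene attacks a benzylic cation and the double bond is regenerated.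

## Compound list
1 | 2,4-dihydroxy-6-methoxyacetophenone | CC(=O)c1c(O)cc(O)cc1OC | starting material
2 | 3-methylbut-2-enal (prenal) | CC(C)=CC=O | starting material
3 | ortho-quinone methide dienone: 4-acetyl-3-hydroxy-5-methoxy-2-(3-methylbut-2-enylidene)cyclohexa-3,5-dien-1-one, butenylidene chain cis to the ring C=O | CC(=O)C1=C(O)/C(=C/C=C(C)C)C(=O)C=C1OC | intermediate
4 | 1-(5-hydroxy-7-methoxy-2,2-dimethyl-2H-chromen-6-yl)ethan-1-one | COc1cc2c(c(O)c1C(C)=O)C=CC(C)(C)O2 | intermediate
5 | 1-(5,7-dimethoxy-2,2-dimethyl-2H-chromen-6-yl)ethan-1-one | COc1cc2c(c(OC)c1C(C)=O)C=CC(C)(C)O2 | intermediate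
6 | rac-1-(5,7-dimethoxy-2,2-dimethyl-2H-chromen-6-yl)ethan-1-ol | COc1cc2c(c(OC)c1C(C)O)C=CC(C)(C)O2 | intermediate
7 | 1-(5,7-dimethoxy-2,2-dimethyl-2H-chromen-6-yl)ethyl cation (contact ion pair, chiral phosphate counter-ion) | C[CH+]c1c(OC)cc2c(c1OC)C=CC(C)(C)O2 | intermediate
8 | 1-{3-[(1S)-1-(5,7-dimethoxy-2,2-dimethyl-2H-chromen-6-yl)ethyl]-5-hydroxy-7-methoxy-2,2-dimethyl-2H-chromen-6-yl}ethan-1-one | COc1cc2c(c(O)c1C(C)=O)C=C([C@H](C)c1c(OC)cc3c(c1OC)C=CC(C)(C)O3)C(C)(C)O2 | target

## Step count and risks
Total step count: 4. Longest linear sequence: 4 (1 → 4 → 5 → 6 → 8).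

**Step 4 (highest risk).**
- The chromene of 6 and of 8 is more electron-rich than that of 4, so self-alkylation and over-alkylation compete.
- Compound 4 can also react at C8 or at oxygen.
- Cation 7 can lose a proton to give the 6-vinylchromene.
- The level of induction is unknown. A modest ee would first be raised by one recrystallisation.

The fallback sets out from 4 and 6 and comes back at 8. It gives up catalytic control and separates bond formation from stereocontrol. The union is run under equilibrating achiral conditions (4-toluenesulfonic acid 2 mol %, CH2Cl2, 0 °C to rt, 5 equiv of 4). Alkylation by the stabilised cation is then reversible, and mass action funnels oligomers of 6 into the racemic dimer F1. Its 5-OH is acylated with (1S,4R)-camphanoyl chloride (Et3N, 4-(dimethylamino)pyridine, CH2Cl2). The diastereomeric esters are separated by crystallisation or chromatography to give the (S)-dimer camphanate F2. Methanolysis (K2CO3 cat., MeOH, 0 °C) then releases 8.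

**Step 1.**
- Attack at C5 of 1 would give the 7-hydroxy-5-methoxy isomer.
- Closure through the chelated oxygen, or self-condensation of 2, could lower the yield.

The fallback sets out from 1 and comes back at 4. It follows the literal biosynthetic order. C-prenylation of 1 between the two hydroxyls (prenyl bromide, aq KOH, 0 °C to rt) gives the 3-prenylacetophenone F3. Hydride abstraction with 2,3-dichloro-5,6-dicyano-1,4-benzoquinone (toluene, rt to 80 °C) produces dienone 3, which electrocyclises through the free 4-oxygen to 4. The regiochemistry is now fixed by the isolated, fully characterised F3.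

**Step 3.**
- Alcohol 6 may ionise, etherify or dehydrate during isolation and storage.

The fallback sets out from 5 and comes back at 7, and hence at 8. The free alcohol is never handled. Ketone 5 is reduced with NaBH4 in MeOH, and the crude 6 is solvolysed in the same flask (pyridinium 4-toluenesulfonate cat., MeOH, rt) to the benzylic methyl ether F4. This ether survives chromatography and storage. It is fed by syringe pump into the step 4 mixture, where the chiral acid ionises it to the same cation 7.

## Further compounds
F1 | step 4 | racemic dimer, rac-1-{3-[1-(5,7-dimethoxy-2,2-dimethyl-2H-chromen-6-yl)ethyl]-5-hydroxy-7-methoxy-2,2-dimethyl-2H-chromen-6-yl}ethan-1-one | COc1cc2c(c(O)c1C(C)=O)C=C(C(C)c1c(OC)cc3c(c1OC)C=CC(C)(C)O3)C(C)(C)O2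
F2 | step 4 | (S)-dimer camphanate, the 5-O-[(1S,4R)-camphanoyl] ester of 8 | COc1cc2c(c(OC(=O)[C@@]34CC[C@@](C)(C(=O)O3)C4(C)C)c1C(C)=O)C=C([C@H](C)c1c(OC)cc3c(c1OC)C=CC(C)(C)O3)C(C)(C)O2
F3 | step 1 | 3-prenylacetophenone, 1-[2,4-dihydroxy-6-methoxy-3-(3-methylbut-2-en-1-yl)phenyl]ethan-1-one | CC(=O)c1c(O)c(CC=C(C)C)c(O)cc1OC
F4 | step 3 | benzylic methyl ether, rac-6-(1-methoxyethyl)-5,7-dimethoxy-2,2-dimethyl-2H-chromene | COC(C)c1c(OC)cc2c(c1OC)C=CC(C)(C)O2
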